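**Retrosynthetic overview**
- The strategy rests on one feature: C1 is the benzylic carbon para to the phenolic oxygen of ring A (the 4-hydroxy-3-methoxyphenyl ring). Oxidation of ring A therefore gives a p-quinone methide that is electrophilic at C1, and the C3 oxygen sits three atoms away.
- Target 20 comes from the trans-4,5-diaryl-1,3-dioxan-2-one 17 by capping the ring A phenol, hydride opening of the carbonate, and global desilylation.
- Carbonate 17 comes from phenol 15: the C1–O bond and the six-membered carbonate ring form together, with C2 controlling C1.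
- Phenol 15 comes from alcohol 11 by Boc2O acylation and hydrogenolysis of the ring A benzyl ether. Ring B (the 3,5-dimethoxy-4-oxygenated ring) stays silylated so that only ring A can be oxidised.
- Alcohol 11 comes from an Evans alkylation of arylacetyl imide 6 with benzylic bromide 8 (C2–CH2 bond and the C2 stereocentre). Both arenes are bought; the dioxanone is the only ring formed (step 8) and is opened in step 10.

Key step: step 8

Assumption: C1 is the carbinol carbon on ring A, C2 the carbon bearing ring B, C3 the CH2OH carbon; quinone methide 16 is expected as a syn/anti mixture about its exocyclic double bond, so that geometry is left open in its SMILES.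

Step 1
Reactants: 1 (4-hydroxy-3,5-dimethoxyphenyl)acetic acid
Product: 3 [3,5-dimethoxy-4-(triisopropylsilyloxy)phenyl]acetic acid, via silyl ester 2 (not isolated)
Conditions: i-Pr3SiCl (2.5 equiv), imidazole, DMF, rt; then K2CO3, MeOH–THF–H2O, rt; acidic work-up
Reagents that add atoms: triisopropylsilyl chloride, CC(C)[Si](Cl)(C(C)C)C(C)C
Why: Phenol and acid are both silylated and the far more labile silyl ester is then hydrolysed selectively, leaving the hindered aryl silyl ether that keeps ring B free of an oxidisable phenol (silyl ether protection).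

Step 2
Reactants: 3 [3,5-dimethoxy-4-(triisopropylsilyloxy)phenyl]acetic acid; 4 (S)-4-benzyl-1,3-oxazolidin-2-one
Product: 6 (S)-4-benzyl-3-{[3,5-dimethoxy-4-(triisopropylsilyloxy)phenyl]acetyl}-1,3-oxazolidin-2-one, via mixed pivalic anhydride 5 (not isolated)
Conditions: t-BuCOCl, Et3N, THF, −20 °C; then 4, LiCl, rt
Reagents that add atoms: none
Why: N-Acylation of the oxazolidinone through the mixed pivalic anhydride under LiCl/Et3N is standard for arylacetic acids and installs the Evans auxiliary without touching the silyl ether.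

Step 3
Reactants: 7 [4-(benzyloxy)-3-methoxyphenyl]methanol
Product: 8 1-(benzyloxy)-4-(bromomethyl)-2-methoxybenzene
Conditions: PBr3, Et2O, 0 °C
Reagents that add atoms: phosphorus tribromide, BrP(Br)Br
Why: PBr3 converts the electron-rich benzylic alcohol into the bromide by displacement of the activated phosphite ester; the labile bromide is used at once.

Step 4
Reactants: 6 (S)-4-benzyl-3-{[3,5-dimethoxy-4-(triisopropylsilyloxy)phenyl]acetyl}-1,3-oxazolidin-2-one; 8 1-(benzyloxy)-4-(bromomethyl)-2-methoxybenzene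
Product: 10 (S)-4-benzyl-3-{(S)-3-[4-(benzyloxy)-3-methoxyphenyl]-2-[3,5-dimethoxy-4-(triisopropylsilyloxy)phenyl]propanoyl}-1,3-oxazolidin-2-one, via sodium enolate 9 (not isolated)
Conditions: NaN(SiMe3)2, THF, −78 °C; then 8, −78 to −40 °C; AcOH quench
Reagents that add atoms: none
Why: Evans asymmetric alkylation: the chelated sodium (Z)-enolate is shielded on one face by the C4 benzyl group of the auxiliary, so the benzylic bromide enters from the opposite face and sets C2 as S.

Step 5
Reactants: 10 (S)-4-benzyl-3-{(S)-3-[4-(benzyloxy)-3-methoxyphenyl]-2-[3,5-dimethoxy-4-(triisopropylsilyloxy)phenyl]propanoyl}-1,3-oxazolidin-2-one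
Product: 11 (S)-3-[4-(benzyloxy)-3-methoxyphenyl]-2-[3,5-dimethoxy-4-(triisopropylsilyloxy)phenyl]propan-1-ol
Conditions: LiBH4, H2O (1 equiv), Et2O, 0 °C
Reagents that add atoms: none
Why: Reductive cleavage of the N-acyl oxazolidinone with LiBH4 gives the primary alcohol and returns the auxiliary under conditions too mild to epimerise the α-aryl centre or cleave the silyl and benzyl ethers.

Step 6
Reactants: 11 (S)-3-[4-(benzyloxy)-3-methoxyphenyl]-2-[3,5-dimethoxy-4-(triisopropylsilyloxy)phenyl]propan-1-ol; 12 di-tert-butyl dicarbonate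
Product: 14 (S)-3-[4-(benzyloxy)-3-methoxyphenyl]-2-[3,5-dimethoxy-4-(triisopropylsilyloxy)phenyl]propyl tert-butyl carbonate, via lithium alkoxide 13 (not isolated)
Conditions: n-BuLi, THF, −78 °C; then 12, −78 to 0 °C
Reagents that add atoms: none
Why: O-Acylation of the preformed lithium alkoxide with Boc2O gives the mixed tert-butyl carbonate and avoids the symmetrical carbonate that amine-catalysed variants can produce.

Step 7
Reactants: 14 (S)-3-[4-(benzyloxy)-3-methoxyphenyl]-2-[3,5-dimethoxy-4-(triisopropylsilyloxy)phenyl]propyl tert-butyl carbonate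
Product: 15 (S)-tert-butyl 2-[3,5-dimethoxy-4-(triisopropylsilyloxy)phenyl]-3-(4-hydroxy-3-methoxyphenyl)propyl carbonate
Conditions: H2 (1 atm), 10% Pd/C, EtOAc, rt
Reagents that add atoms: none
Why: Catalytic hydrogenolysis cleaves only the aryl benzyl ether, leaving the aliphatic tert-butyl carbonate, the aryl silyl ether and C2 untouched, and frees the ring A phenol needed for the oxidation.

Step 8
Reactants: 15 (S)-tert-butyl 2-[3,5-dimethoxy-4-(triisopropylsilyloxy)phenyl]-3-(4-hydroxy-3-methoxyphenyl)propyl carbonate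
Product: 17 (4S,5S)-5-[3,5-dimethoxy-4-(triisopropylsilyloxy)phenyl]-4-(4-hydroxy-3-methoxyphenyl)-1,3-dioxan-2-one, via quinone methide 16 (not isolated)
Conditions: Ag2O (3 equiv), 4 Å molecular sieves, CH2Cl2, 0 °C to rt, dark; filter through Celite under argon; then (PhO)2P(O)OH (10 mol%), CH2Cl2, −40 °C
Reagents that add atoms: none
Why: Proposed new method: Ag2O, which attacks only the free phenol of ring A, should take 15 by two-electron oxidation to p-quinone methide 16 (exocyclic carbon = C1); once the basic silver residues are filtered off, the phosphoric acid activates the dienone oxygen so that the carbonyl oxygen of the tert-butyl carbonate adds to C1, ring A rearomatises and the 2-tert-butoxy-1,3-dioxan-2-ylium ion sheds isobutene. The closest known reaction types are the Ag2O oxidation of 4-alkylphenols to quinone methides, the acid-catalysed 1,6-addition of oxygen nucleophiles to p-quinone methides (as in lignin quinone methide chemistry) and the cyclisation of tert-butyl carbonates onto cationic carbon (iodocarbonate-type closures); the neutral carbonate is too weak a nucleophile for the unactivated quinone methide, hence the acid co-catalyst. The 1,3-dioxan-2-one ring closes in the 6-exo-trig mode, the C1=C(ring A) bond lying outside the new ring. The new C1 stereocentre is controlled by C2: allylic 1,3-strain holds the C2–H in the plane of the quinone methide, the CH2O tether delivers oxygen to one face through a chair with both aryl groups equatorial, giving the trans (4S,5S) carbonate, and acid-reversible ionisation of the para-hydroxybenzylic C–O bond should let any cis isomer drain to this diequatorial isomer. The step needs chemoselectivity between the rings, secured by the silyl ether on ring B (no phenol to oxidise, and Ag2O does not abstract the benzylic C2–H), and capture faster than tautomerisation of 16 to the stilbene, which would erase C2; this is secured by the intramolecular six-membered closure at low temperature in an aprotic, base-free medium.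

Step 9
Reactants: 17 (4S,5S)-5-[3,5-dimethoxy-4-(triisopropylsilyloxy)phenyl]-4-(4-hydroxy-3-methoxyphenyl)-1,3-dioxan-2-one
Product: 18 (4S,5S)-5-[3,5-dimethoxy-4-(triisopropylsilyloxy)phenyl]-4-[3-methoxy-4-(triisopropylsilyloxy)phenyl]-1,3-dioxan-2-one
Conditions: i-Pr3SiOTf, 2,6-lutidine, CH2Cl2, −78 °C (on crude 17)
Reagents that add atoms: triisopropylsilyl trifluoromethanesulfonate, CC(C)[Si](OS(=O)(=O)C(F)(F)F)(C(C)C)C(C)C
Why: Low-temperature silylation with a hindered base caps the ring A phenol, so that the carbonate at C1 can no longer be expelled through a para-phenoxide (the reason basic methanolysis of 17 itself is avoided).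

Step 10
Reactants: 18 (4S,5S)-5-[3,5-dimethoxy-4-(triisopropylsilyloxy)phenyl]-4-[3-methoxy-4-(triisopropylsilyloxy)phenyl]-1,3-dioxan-2-one
Product: 19 (1S,2S)-2-[3,5-dimethoxy-4-(triisopropylsilyloxy)phenyl]-1-[3-methoxy-4-(triisopropylsilyloxy)phenyl]propane-1,3-diol
Conditions: LiAlH4, THF, 0 °C
Reagents that add atoms: none
Why: Hydride reduction of the cyclic carbonate removes the carbonyl carbon as methanol and frees the 1,3-diol without breaking the C1–O or C3–O bond, so both stereocentres are retained.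

Step 11
Reactants: 19 (1S,2S)-2-[3,5-dimethoxy-4-(triisopropylsilyloxy)phenyl]-1-[3-methoxy-4-(triisopropylsilyloxy)phenyl]propane-1,3-diol
Product: 20 (1S,2S)-2-(4-hydroxy-3,5-dimethoxyphenyl)-1-(4-hydroxy-3-methoxyphenyl)propane-1,3-diol
Conditions: Bu4NF, AcOH, THF, 0 °C to rt
Reagents that add atoms: none
Why: Fluoride cleaves both aryl silyl ethers, and the AcOH buffer keeps the freed para-hydroxybenzylic alcohol away from strongly basic phenoxide conditions.

**Compound list**
1 | (4-hydroxy-3,5-dimethoxyphenyl)acetic acid | COc1cc(CC(=O)O)cc(OC)c1O | starting material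
2 | triisopropylsilyl [3,5-dimethoxy-4-(triisopropylsilyloxy)phenyl]acetate | COc1cc(CC(=O)O[Si](C(C)C)(C(C)C)C(C)C)cc(OC)c1O[Si](C(C)C)(C(C)C)C(C)C | intermediate
3 | [3,5-dimethoxy-4-(triisopropylsilyloxy)phenyl]acetic acid | COc1cc(CC(=O)O)cc(OC)c1O[Si](C(C)C)(C(C)C)C(C)C | intermediate
4 | (S)-4-benzyl-1,3-oxazolidin-2-one | O=C1N[C@@H](Cc2ccccc2)CO1 | starting material
5 | [3,5-dimethoxy-4-(triisopropylsilyloxy)phenyl]acetic pivalic anhydride | COc1cc(CC(=O)OC(=O)C(C)(C)C)cc(OC)c1O[Si](C(C)C)(C(C)C)C(C)C | intermediate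
6 | (S)-4-benzyl-3-{[3,5-dimethoxy-4-(triisopropylsilyloxy)phenyl]acetyl}-1,3-oxazolidin-2-one | COc1cc(CC(=O)N2[C@@H](Cc3ccccc3)COC2=O)cc(OC)c1O[Si](C(C)C)(C(C)C)C(C)C | intermediate
7 | [4-(benzyloxy)-3-methoxyphenyl]methanol | COc1cc(CO)ccc1OCc1ccccc1 | starting material
8 | 1-(benzyloxy)-4-(bromomethyl)-2-methoxybenzene | COc1cc(CBr)ccc1OCc1ccccc1 | intermediate
9 | sodium (Z)-enolate of 6 | COc1cc(/C=C(\[O-])N2[C@@H](Cc3ccccc3)COC2=O)cc(OC)c1O[Si](C(C)C)(C(C)C)C(C)C.[Na+] | intermediate
10 | (S)-4-benzyl-3-{(S)-3-[4-(benzyloxy)-3-methoxyphenyl]-2-[3,5-dimethoxy-4-(triisopropylsilyloxy)phenyl]propanoyl}-1,3-oxazolidin-2-one | COc1cc(C[C@H](C(=O)N2[C@@H](Cc3ccccc3)COC2=O)c4cc(OC)c(O[Si](C(C)C)(C(C)C)C(C)C)c(OC)c4)ccc1OCc5ccccc5 | intermediate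
11 | (S)-3-[4-(benzyloxy)-3-methoxyphenyl]-2-[3,5-dimethoxy-4-(triisopropylsilyloxy)phenyl]propan-1-ol | COc1cc(C[C@H](CO)c2cc(OC)c(O[Si](C(C)C)(C(C)C)C(C)C)c(OC)c2)ccc1OCc3ccccc3 | intermediate
12 | di-tert-butyl dicarbonate | CC(C)(C)OC(=O)OC(=O)OC(C)(C)C | starting material
13 | lithium alkoxide of 11 | COc1cc(C[C@H](C[O-])c2cc(OC)c(O[Si](C(C)C)(C(C)C)C(C)C)c(OC)c2)ccc1OCc3ccccc3.[Li+] | intermediate
14 | (S)-3-[4-(benzyloxy)-3-methoxyphenyl]-2-[3,5-dimethoxy-4-(triisopropylsilyloxy)phenyl]propyl tert-butyl carbonate | COc1cc(C[C@H](COC(=O)OC(C)(C)C)c2cc(OC)c(O[Si](C(C)C)(C(C)C)C(C)C)c(OC)c2)ccc1OCc3ccccc3 | intermediate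
15 | (S)-tert-butyl 2-[3,5-dimethoxy-4-(triisopropylsilyloxy)phenyl]-3-(4-hydroxy-3-methoxyphenyl)propyl carbonate | COc1cc(C[C@H](COC(=O)OC(C)(C)C)c2cc(OC)c(O[Si](C(C)C)(C(C)C)C(C)C)c(OC)c2)ccc1O | intermediate
16 | tert-butyl (S)-2-[3,5-dimethoxy-4-(triisopropylsilyloxy)phenyl]-3-(3-methoxy-4-oxocyclohexa-2,5-dien-1-ylidene)propyl carbonate | COC1=CC(=C[C@H](COC(=O)OC(C)(C)C)c2cc(OC)c(O[Si](C(C)C)(C(C)C)C(C)C)c(OC)c2)C=CC1=O | intermediate
17 | (4S,5S)-5-[3,5-dimethoxy-4-(triisopropylsilyloxy)phenyl]-4-(4-hydroxy-3-methoxyphenyl)-1,3-dioxan-2-one | COc1cc([C@@H](OC(=O)O2)[C@H](C2)c3cc(OC)c(O[Si](C(C)C)(C(C)C)C(C)C)c(OC)c3)ccc1O | intermediate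
18 | (4S,5S)-5-[3,5-dimethoxy-4-(triisopropylsilyloxy)phenyl]-4-[3-methoxy-4-(triisopropylsilyloxy)phenyl]-1,3-dioxan-2-one | COc1cc([C@@H](OC(=O)O2)[C@H](C2)c3cc(OC)c(O[Si](C(C)C)(C(C)C)C(C)C)c(OC)c3)ccc1O[Si](C(C)C)(C(C)C)C(C)C | intermediate
19 | (1S,2S)-2-[3,5-dimethoxy-4-(triisopropylsilyloxy)phenyl]-1-[3-methoxy-4-(triisopropylsilyloxy)phenyl]propane-1,3-diol | COc1cc([C@@H](O)[C@H](CO)c2cc(OC)c(O[Si](C(C)C)(C(C)C)C(C)C)c(OC)c2)ccc1O[Si](C(C)C)(C(C)C)C(C)C | intermediate
20 | (1S,2S)-2-(4-hydroxy-3,5-dimethoxyphenyl)-1-(4-hydroxy-3-methoxyphenyl)propane-1,3-diol | COc1cc([C@@H](O)[C@H](CO)c2cc(OC)c(O)c(OC)c2)ccc1O | target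

**Step count**
Total step count: 11. Longest linear sequence: 10 steps (steps 1, 2 and 4 to 11, from compound 1).

**Steps most likely to fail**

Step 8 (the one step beyond known chemistry). Three things may go wrong. The ring A phenoxyl radical may couple at its free ortho position instead of going on to the quinone methide. The quinone methide may tautomerise to the stilbene, which erases C2. The weakly nucleophilic carbonate may add too slowly or with poor facial selectivity at C1. The fallback makes the C1–O bond together with the C1–C2 bond by known aldol chemistry and sets out from imide 6. Vanillin is silylated (i-Pr3SiCl, imidazole, DMF) to 3-methoxy-4-(triisopropylsilyloxy)benzaldehyde F1. An anti-selective aldol addition of 6 to F1 catalysed by MgCl2 (MgCl2, Et3N, Me3SiCl, EtOAc, rt) should then give (S)-4-benzyl-3-{(2R,3S)-2-[3,5-dimethoxy-4-(triisopropylsilyloxy)phenyl]-3-[3-methoxy-4-(triisopropylsilyloxy)phenyl]-3-(trimethylsilyloxy)propanoyl}-1,3-oxazolidin-2-one F2. Here the chelated enolate is attacked on the same face as in step 4, and the anti relationship corresponds to the trans carbonate. CF3CO2H in MeOH removes the trimethylsilyl group to give (S)-4-benzyl-3-{(2R,3S)-2-[3,5-dimethoxy-4-(triisopropylsilyloxy)phenyl]-3-hydroxy-3-[3-methoxy-4-(triisopropylsilyloxy)phenyl]propanoyl}-1,3-oxazolidin-2-one F3. LiBH4 reduction releases diol 19, where the route is rejoined before step 11.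

Step 9. The para-hydroxybenzylic C1–O bond of 17 may ionise during handling or silylation, re-forming the quinone methide and leading to epimerisation at C1 or elimination. The fallback leaves the phenol uncapped and sets out from 17. Excess i-Bu2AlH in CH2Cl2 at −78 °C turns the phenol into a poorly electron-releasing aluminium phenoxide and reduces the carbonate. This should give (1S,2S)-2-[3,5-dimethoxy-4-(triisopropylsilyloxy)phenyl]-1-(4-hydroxy-3-methoxyphenyl)propane-1,3-diol F4. Bu4NF/AcOH then removes the remaining silyl ether and gives target 20 directly.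

Step 4. The acidic α-aryl centre may epimerise under the enolate conditions, and the electron-rich bromide 8 may decompose, eroding yield and diastereoselectivity. The fallback sets C2 by asymmetric hydrogenation and sets out from acid 3. Perkin condensation with commercial 4-(benzyloxy)-3-methoxybenzaldehyde (Ac2O, Et3N, 110 °C, then aqueous hydrolysis) should give (E)-3-[4-(benzyloxy)-3-methoxyphenyl]-2-[3,5-dimethoxy-4-(triisopropylsilyloxy)phenyl]acrylic acid F5. Hydrogenation with Ru(OAc)2[BINAP] (whichever enantiomer leads to the S acid; H2, MeOH) should give (S)-3-[4-(benzyloxy)-3-methoxyphenyl]-2-[3,5-dimethoxy-4-(triisopropylsilyloxy)phenyl]propanoic acid F6. The sense is assigned by a test run. BH3·THF reduction then gives alcohol 11, where the route is rejoined before step 6.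

Further compounds
F1 | step 8 | 3-methoxy-4-(triisopropylsilyloxy)benzaldehyde | COc1cc(C=O)ccc1O[Si](C(C)C)(C(C)C)C(C)C
F2 | step 8 | (S)-4-benzyl-3-{(2R,3S)-2-[3,5-dimethoxy-4-(triisopropylsilyloxy)phenyl]-3-[3-methoxy-4-(triisopropylsilyloxy)phenyl]-3-(trimethylsilyloxy)propanoyl}-1,3-oxazolidin-2-one | COc1cc([C@@H](O[Si](C)(C)C)[C@H](C(=O)N2[C@@H](Cc3ccccc3)COC2=O)c4cc(OC)c(O[Si](C(C)C)(C(C)C)C(C)C)c(OC)c4)ccc1O[Si](C(C)C)(C(C)C)C(C)C
F3 | step 8 | (S)-4-benzyl-3-{(2R,3S)-2-[3,5-dimethoxy-4-(triisopropylsilyloxy)phenyl]-3-hydroxy-3-[3-methoxy-4-(triisopropylsilyloxy)phenyl]propanoyl}-1,3-oxazolidin-2-one | COc1cc([C@@H](O)[C@H](C(=O)N2[C@@H](Cc3ccccc3)COC2=O)c4cc(OC)c(O[Si](C(C)C)(C(C)C)C(C)C)c(OC)c4)ccc1O[Si](C(C)C)(C(C)C)C(C)C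
F4 | step 9 | (1S,2S)-2-[3,5-dimethoxy-4-(triisopropylsilyloxy)phenyl]-1-(4-hydroxy-3-methoxyphenyl)propane-1,3-diol | COc1cc([C@@H](O)[C@H](CO)c2cc(OC)c(O[Si](C(C)C)(C(C)C)C(C)C)c(OC)c2)ccc1O
F5 | step 4 | (E)-3-[4-(benzyloxy)-3-methoxyphenyl]-2-[3,5-dimethoxy-4-(triisopropylsilyloxy)phenyl]acrylic acid | COc1cc(/C=C(/C(=O)O)c2cc(OC)c(O[Si](C(C)C)(C(C)C)C(C)C)c(OC)c2)ccc1OCc3ccccc3
F6 | step 4 | (S)-3-[4-(benzyloxy)-3-methoxyphenyl]-2-[3,5-dimethoxy-4-(triisopropylsilyloxy)phenyl]propanoic acid | COc1cc(C[C@H](C(=O)O)c2cc(OC)c(O[Si](C(C)C)(C(C)C)C(C)C)c(OC)c2)ccc1OCc3ccccc3
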